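**Retrosynthetic overview**

1. GA98 (the target gibberellin, 2β-hydroxy-GA44) ⇒ (ester and acetate hydrolysis, Wittig at C16) 16-oxo lactone 23 ⇒ (O–C20 bond by amidyl-radical 1,6-hydrogen transfer) C19 primary amide 19, in which C20 is still a methyl group.
2. The strategy rests on ring A: the C19 carbonyl on C4 and the C20 methyl on C10 are cis-1,3-diaxial on the α face, so the δ-lactone (C4–C19–O–C20–C10–C5) needs only one O–C20 bond between neighbours and can be made last.
3. 19 ⇒ Δ2 acid 13 (β-face hydroboration sets C2; the alkene comes from C19-acid-directed dehydrogenation) ⇒ ring-contracted diester 8.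
4. 8 ⇒ 6-diazo-7-ketone 6 (Wolff contraction of ring B, C6 set by equilibration) ⇒ 7β-hydroxysteviol 2 ⇒ steviol 1, which supplies rings A, C, D, the 13-OH and all other stereocentres.
5. Ring order: A, C and D from steviol; five-membered ring B (C5, C6, C8, C9, C10) in step 5; lactone ring in step 14.

Key step: step 14

Assumption (chemistry): the C7 hydroxylase is used as a recombinant E. coli lysate and is the one non-commercial catalyst; steviol and all other materials are commercial.

**Route**

Step 1
Reactants: 1 steviol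
Product: 2 7β-hydroxysteviol (ent-7α,13-dihydroxykaur-16-en-19-oic acid)
Conditions: α-ketoglutarate-dependent non-heme iron dioxygenase (the enzyme is chosen by screening for 7β-alcohol 2; clarified lysate of recombinant E. coli), α-ketoglutaric acid, FeSO4 (cat.), ascorbic acid, air, phosphate buffer pH 7.5 with 5% DMSO, 28 °C
Reagents that add atoms: dioxygen, O=O
Why: Enzymatic C–H hydroxylation by a dioxygenase that has to accept steviol and hydroxylate the C7 methylene with retention at the axial 7β-hydrogen, which puts the only handle on ring B next to quaternary C8 (the C7 configuration is erased in step 3).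

Step 2
Reactants: 2 7β-hydroxysteviol
Product: 3 benzyl 7β-hydroxysteviolate
Conditions: BnBr, K2CO3, DMF, 23 °C
Reagents that add atoms: benzyl bromide, BrCc1ccccc1
Why: Carboxylate O-alkylation (SN2 on benzyl bromide) esterifies the hindered axial C19 acid without touching the secondary and tertiary hydroxyls, and the ester keeps the acid from interfering in the enolate and carbene chemistry at C6 in steps 4 and 5.

Step 3
Reactants: 3 benzyl 7β-hydroxysteviolate
Product: 4 benzyl 7-oxosteviolate
Conditions: Dess–Martin periodinane, NaHCO3, CH2Cl2, 0 → 23 °C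
Reagents that add atoms: none
Why: Dess–Martin oxidation of the secondary 7-alcohol to the ketone, with the tertiary allylic 13-hydroxyl and the exocyclic alkene inert under the buffered conditions.

Step 4
Reactants: 4 benzyl 7-oxosteviolate
Product: 6 benzyl 6-diazo-7-oxosteviolate, via C6-trifluoroacetyl ketone 5 (not isolated)
Conditions: LiN(SiMe3)2 (3.2 equiv), THF, −78 °C; CF3CO2CH2CF3; 1 M HCl work-up; then MsN3, Et3N, H2O (1 equiv), MeCN, 23 °C
Reagents that add atoms: 2,2,2-trifluoroethyl trifluoroacetate, O=C(OCC(F)(F)F)C(F)(F)F (trifluoroacetyl group carried only in 5); methanesulfonyl azide, CS(=O)(=O)N=[N+]=[N-]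
Why: Deacylative (Regitz-type) diazo transfer, in which the 7-ketone can enolise only toward C6 because C8 is quaternary, the lithium enolate is C-trifluoroacetylated, and the activated β-diketone takes the diazo group from the sulfonyl azide with loss of the trifluoroacetyl group as its sulfonamide.

Step 5
Reactants: 6 benzyl 6-diazo-7-oxosteviolate
Product: 8 GA53 19-benzyl 7-methyl diester, via ring-contracted ketene 7 (not isolated)
Conditions: hν (300 nm), MeOH, 0 °C; then NaOMe (cat.), MeOH, 23 °C
Reagents that add atoms: methanol, CO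
Why: Photochemical Wolff rearrangement of the s-cis-locked cyclic α-diazo ketone, in which C8 migrates from C7 to C6 with retention as N2 leaves, methanol adds to the ketene to give the C7 methyl ester on the new five-membered ring B, and NaOMe should equilibrate C6 to the more stable epimer with the ester β, trans to C4 and clear of the axial C19 ester (H6 α, trans to H5).

Step 6
Reactants: 8 GA53 19-benzyl 7-methyl diester
Product: 9 13-O-acetyl-GA53 19-benzyl 7-methyl diester
Conditions: Ac2O, DMAP, Et3N, CH2Cl2, 40 °C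
Reagents that add atoms: acetic anhydride, CC(=O)OC(C)=O
Why: DMAP-catalysed acylation of the tertiary 13-hydroxyl under basic conditions, which avoid the acid-induced rearrangement of the 13-hydroxy-16-ene unit and give a group that cannot form an alkoxyl radical in step 14.

Step 7
Reactants: 9 13-O-acetyl-GA53 19-benzyl 7-methyl diester
Product: 11 13-acetoxy-16-oxo-17-nor-ent-gibberellane-7,19-dioic acid 19-benzyl 7-methyl diester, via spiro ozonide 10 (not isolated)
Conditions: O3, CH2Cl2, −78 °C (Sudan Red 7B end point); then PPh3, −78 → 23 °C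
Reagents that add atoms: ozone, [O-][O+]=O
Why: Ozonolysis of the only alkene, the exocyclic C16=C17 bond (dye end point to spare the benzyl arene), then reductive cleavage of the ozonide, so that the alkene is stored as the 16-ketone through the oxidative steps.

Step 8
Reactants: 11 13-acetoxy-16-oxo-17-nor-ent-gibberellane-7,19-dioic acid 19-benzyl 7-methyl diester
Product: 12 13-acetoxy-16-oxo-17-nor-ent-gibberellane-7,19-dioic acid 7-methyl ester (free C19 acid)
Conditions: H2 (1 atm), Pd/C (10% palladium on carbon), EtOAc, 23 °C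
Reagents that add atoms: none
Why: Hydrogenolysis of the benzyl ester frees the C19 acid needed as directing group, and no other group is reducible under these conditions.

Step 9
Reactants: 12 13-acetoxy-16-oxo-17-nor-ent-gibberellane-7,19-dioic acid 7-methyl ester
Product: 13 13-acetoxy-16-oxo-17-nor-ent-gibberell-2-ene-7,19-dioic acid 7-methyl ester (Δ2 acid)
Conditions: Pd(OAc)2 (10 mol%), bidentate pyridine–pyridone ligand (12 mol%), Ag2CO3 (2 equiv), Na2HPO4, (CF3)2CHOH, 110 °C
Reagents that add atoms: none
Why: Ligand-enabled β,γ-dehydrogenation of an α-quaternary aliphatic acid, in which carboxylate-bound divalent palladium metalates the cis hydrogen of the C3 methylene (H5 is trans to the carboxyl and palladation of the C18 methyl is reversible and unproductive) and β-hydride elimination toward C2, the only direction open because C4 is quaternary, gives the Δ2 acid with Ag2CO3 as terminal oxidant.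

Step 10
Reactants: 13 Δ2 acid
Product: 14 13-acetoxy-16,16-ethylenedioxy-17-nor-ent-gibberell-2-ene-7,19-dioic acid 7-methyl ester
Conditions: HOCH2CH2OH, TsOH·H2O (cat.), benzene, reflux (Dean–Stark)
Reagents that add atoms: ethylene glycol, OCCO
Why: Acid-catalysed ketalisation with azeotropic removal of water masks the 16-ketone against the borane of step 11, while the unactivated 1,2-disubstituted alkene should not be protonated by the catalytic acid and the hindered C19 acid does not esterify.

Step 11
Reactants: 14 13-acetoxy-16,16-ethylenedioxy-17-nor-ent-gibberell-2-ene-7,19-dioic acid 7-methyl ester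
Product: 16 13-acetoxy-16,16-ethylenedioxy-2β-hydroxy-17-nor-ent-gibberellane-7,19-dioic acid 7-methyl ester, via C2 organoborane 15 (not isolated)
Conditions: 9-BBN (3.5 equiv), THF, 23 → 65 °C; then NaOH, H2O2, H2O, 0 → 23 °C; acidify to pH 4
Reagents that add atoms: 9-borabicyclo[3.3.1]nonane, [BH]1C2CCCC1CCC2 (boron carried only in 15); hydrogen peroxide, OO (the C2 oxygen)
Why: Hydroboration–oxidation, in which 9-BBN first ties up the acid as its acyloxyborane and then adds syn across C2=C3 from the β face, opposite the axial C19 group on C4 and the axial C20 methyl on C10, with boron on C2 away from quaternary C4, so that oxidation with retention should give the equatorial 2β-alcohol.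

Step 12
Reactants: 16 13-acetoxy-16,16-ethylenedioxy-2β-hydroxy-17-nor-ent-gibberellane-7,19-dioic acid 7-methyl ester
Product: 17 2β,13-diacetoxy-16,16-ethylenedioxy-17-nor-ent-gibberellane-7,19-dioic acid 7-methyl ester
Conditions: Ac2O, DMAP, Et3N, CH2Cl2, 23 °C; aq. NaHCO3 work-up
Reagents that add atoms: acetic anhydride, CC(=O)OC(C)=O
Why: DMAP-catalysed acetylation of the equatorial 2β-hydroxyl, which also restores the tertiary 13-acetate should the alkaline peroxide of step 11 have cleaved part of it, while the bicarbonate work-up returns any mixed anhydride at C19 to the free acid.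

Step 13
Reactants: 17 2β,13-diacetoxy-16,16-ethylenedioxy-17-nor-ent-gibberellane-7,19-dioic acid 7-methyl ester
Product: 19 methyl 2β,13-diacetoxy-19-amino-16,16-ethylenedioxy-19-oxo-17-nor-ent-gibberellan-7-oate (C19 primary amide), via C19 acid chloride 18 (not isolated)
Conditions: Me2C=C(Cl)NMe2, CH2Cl2, 0 → 23 °C; then NH3 (0.5 M in dioxane), 0 °C
Reagents that add atoms: 1-chloro-N,N,2-trimethylprop-1-en-1-amine, CC(C)=C(Cl)N(C)C (chlorine carried only in 18); ammonia, N
Why: Neutral conversion of the hindered C19 acid into its chloride with the α-chloroenamine, which spares the ketal, then acylation of ammonia gives the primary amide that serves as the relay group.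

Step 14
Reactants: 19 C19 primary amide
Product: 23 16-oxo-17-nor-GA98 methyl ester 2,13-diacetate, via N-iodo amide 20 (not isolated), via C20 iodide 21 (not isolated), via cyclic imidate 22 (not isolated)
Conditions: PhI(OAc)2 (2.2 equiv), I2 (1.2 equiv), CH2Cl2, hν (tungsten lamp), 25 °C; aq. Na2S2O3 wash; then 1 M HCl, THF, 40 °C
Reagents that add atoms: water, O (carbonyl oxygens of the lactone and of the 16-ketone); iodine, II (carried only in 20 and 21)
Why: Acetyl hypoiodite, formed from PhI(OAc)2 and I2, N-iodinates the primary amide; light cleaves the N–I bond, and the amidyl radical, held on the α face by the axial C4–C19 bond, takes a hydrogen from the syn-axial C20 methyl through a seven-membered transition state (1,6-hydrogen atom transfer), after which the C20 radical is capped by iodine. The neopentyl iodide, activated by excess trivalent iodine, is displaced by the amide oxygen in a 6-exo-tet closure to the cyclic imidate, and aqueous acid hydrolyses C=NH to the six-membered 19,20-lactone while also removing the dioxolane. The closest known reaction type is the Hofmann–Löffler–Freytag-type lactonisation of N-iodo carboxamides (hypoiodite variant), a radical relay of the kind used to join 1,3-diaxial C19 and C20 groups in diterpenoids. No stereocentre is formed; the cis-diaxial placement of C19 and C20, fixed at C4 and C10 since steviol, is what allows both the hydrogen transfer and the closure. The step needs site selectivity for C20 over the axial H2α and H6α, which lie within 1,5-reach of the nitrogen: H2α is geminal to the acetoxy group and H6α is α to the methyl ester, so both are polarity-mismatched for the electrophilic amidyl radical, whereas the C20 hydrogens are unactivated and closest. Having iodine present from the start in non-nucleophilic CH2Cl2 should let N-iodination outrun an ionic Hofmann rearrangement, and no alkene is present to be iodinated because C16 is carried as the ketal.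

Step 15
Reactants: 23 16-oxo-17-nor-GA98 methyl ester 2,13-diacetate; 24 methyltriphenylphosphonium bromide
Product: 25 GA98 methyl ester 2,13-diacetate
Conditions: Ph3PCH3Br (24, 5 equiv), KOtBu (4.5 equiv), THF, 0 → 23 °C
Reagents that add atoms: methyltriphenylphosphonium bromide, C[P+](c1ccccc1)(c1ccccc1)c1ccccc1.[Br-]
Why: Wittig methylenation of the hindered 16-ketone with excess Ph3P=CH2 restores C16=C17, while esters, lactone and acetates should not react with the non-stabilised ylide at this temperature.

Step 16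
Reactants: 25 GA98 methyl ester 2,13-diacetate
Product: 27 GA98, via ring-opened dipotassium salt 26 (not isolated)
Conditions: KOH (2 M), MeOH/H2O, 70 °C; then HCl to pH 2.5, 0 → 23 °C
Reagents that add atoms: potassium hydroxide, [K+].[OH-] (oxygen of the C7 carboxyl group)
Why: Saponification removes both acetates, hydrolyses the hindered C7 methyl ester and opens the δ-lactone, and acidification recloses the lactone between the cis-diaxial C19 carboxyl and C20 hydroxymethyl (the 2β-hydroxyl and C7 cannot reach), leaving the C7 acid free and C6 in its more stable configuration.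

**Compound list**

1 | steviol (ent-13-hydroxykaur-16-en-19-oic acid) | C=C1C[C@]23C[C@@]1(O)CC[C@H]2[C@]1(C)CCC[C@@](C)(C(=O)O)[C@H]1CC3 | starting material
2 | 7β-hydroxysteviol (ent-7α,13-dihydroxykaur-16-en-19-oic acid) | C=C1C[C@]23C[C@@]1(O)CC[C@H]2[C@]1(C)CCC[C@@](C)(C(=O)O)[C@H]1C[C@@H]3O | intermediate
3 | benzyl 7β-hydroxysteviolate | C=C1C[C@]23C[C@@]1(O)CC[C@H]2[C@]1(C)CCC[C@@](C)(C(=O)OCc4ccccc4)[C@H]1C[C@@H]3O | intermediate
4 | benzyl 7-oxosteviolate (benzyl ent-13-hydroxy-7-oxokaur-16-en-19-oate) | C=C1C[C@]23C[C@@]1(O)CC[C@H]2[C@]1(C)CCC[C@@](C)(C(=O)OCc4ccccc4)[C@H]1CC3=O | intermediate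
5 | benzyl 6-trifluoroacetyl-7-oxosteviolate (C6 unassigned, enolised; not isolated) | C=C1C[C@]23C[C@@]1(O)CC[C@H]2[C@]1(C)CCC[C@@](C)(C(=O)OCc4ccccc4)[C@H]1C(C(=O)C(F)(F)F)C3=O | intermediate
6 | benzyl 6-diazo-7-oxosteviolate | C=C1C[C@]23C[C@@]1(O)CC[C@H]2[C@]1(C)CCC[C@@](C)(C(=O)OCc4ccccc4)[C@H]1C(=[N+]=[N-])C3=O | intermediate
7 | ring-contracted ketene, C6=C7=O on ring B (not isolated) | C=C1C[C@]23C[C@@]1(O)CC[C@H]2[C@]1(C)CCC[C@@](C)(C(=O)OCc4ccccc4)[C@H]1C3=C=O | intermediate
8 | GA53 19-benzyl 7-methyl diester (diester of 13-hydroxy-ent-gibberell-16-ene-7,19-dioic acid, H6 α) | C=C1C[C@]23C[C@@]1(O)CC[C@H]2[C@]1(C)CCC[C@@](C)(C(=O)OCc4ccccc4)[C@H]1[C@@H]3C(=O)OC | intermediate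
9 | 13-O-acetyl-GA53 19-benzyl 7-methyl diester | C=C1C[C@]23C[C@@]1(OC(C)=O)CC[C@H]2[C@]1(C)CCC[C@@](C)(C(=O)OCc4ccccc4)[C@H]1[C@@H]3C(=O)OC | intermediate
10 | 16,17-ozonide of 9 (spiro 1,2,4-trioxolane at C16, configuration at C16 unassigned; not isolated) | C14(OOCO4)C[C@]23C[C@@]1(OC(C)=O)CC[C@H]2[C@]1(C)CCC[C@@](C)(C(=O)OCc4ccccc4)[C@H]1[C@@H]3C(=O)OC | intermediate
11 | 13-acetoxy-16-oxo-17-nor-ent-gibberellane-7,19-dioic acid 19-benzyl 7-methyl diester | O=C1C[C@]23C[C@@]1(OC(C)=O)CC[C@H]2[C@]1(C)CCC[C@@](C)(C(=O)OCc4ccccc4)[C@H]1[C@@H]3C(=O)OC | intermediate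
12 | 13-acetoxy-16-oxo-17-nor-ent-gibberellane-7,19-dioic acid 7-methyl ester (free C19 acid) | O=C1C[C@]23C[C@@]1(OC(C)=O)CC[C@H]2[C@]1(C)CCC[C@@](C)(C(=O)O)[C@H]1[C@@H]3C(=O)OC | intermediate
13 | 13-acetoxy-16-oxo-17-nor-ent-gibberell-2-ene-7,19-dioic acid 7-methyl ester (Δ2 acid) | O=C1C[C@]23C[C@@]1(OC(C)=O)CC[C@H]2[C@]1(C)CC=C[C@@](C)(C(=O)O)[C@H]1[C@@H]3C(=O)OC | intermediate
14 | 13-acetoxy-16,16-ethylenedioxy-17-nor-ent-gibberell-2-ene-7,19-dioic acid 7-methyl ester | C14(OCCO4)C[C@]23C[C@@]1(OC(C)=O)CC[C@H]2[C@]1(C)CC=C[C@@](C)(C(=O)O)[C@H]1[C@@H]3C(=O)OC | intermediate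
15 | 2β-(9-borabicyclo[3.3.1]nonan-9-yl) adduct of 14, C19 acid as its acyloxyborane (not isolated) | C14(OCCO4)C[C@]23C[C@@]1(OC(C)=O)CC[C@H]2[C@]1(C)C[C@H](B5C6CCCC5CCC6)C[C@@](C)(C(=O)OB5C6CCCC5CCC6)[C@H]1[C@@H]3C(=O)OC | intermediate
16 | 13-acetoxy-16,16-ethylenedioxy-2β-hydroxy-17-nor-ent-gibberellane-7,19-dioic acid 7-methyl ester | C14(OCCO4)C[C@]23C[C@@]1(OC(C)=O)CC[C@H]2[C@]1(C)C[C@H](O)C[C@@](C)(C(=O)O)[C@H]1[C@@H]3C(=O)OC | intermediate
17 | 2β,13-diacetoxy-16,16-ethylenedioxy-17-nor-ent-gibberellane-7,19-dioic acid 7-methyl ester | C14(OCCO4)C[C@]23C[C@@]1(OC(C)=O)CC[C@H]2[C@]1(C)C[C@H](OC(C)=O)C[C@@](C)(C(=O)O)[C@H]1[C@@H]3C(=O)OC | intermediate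
18 | C19 acid chloride of 17 (not isolated) | C14(OCCO4)C[C@]23C[C@@]1(OC(C)=O)CC[C@H]2[C@]1(C)C[C@H](OC(C)=O)C[C@@](C)(C(Cl)=O)[C@H]1[C@@H]3C(=O)OC | intermediate
19 | C19 primary amide: 2β,13-diacetoxy, 16,16-ethylenedioxy, 17-nor, C7 methyl ester, C20 methyl (key-step precursor) | C14(OCCO4)C[C@]23C[C@@]1(OC(C)=O)CC[C@H]2[C@]1(C)C[C@H](OC(C)=O)C[C@@](C)(C(N)=O)[C@H]1[C@@H]3C(=O)OC | intermediate
20 | N-iodo amide of 19 (not isolated) | C14(OCCO4)C[C@]23C[C@@]1(OC(C)=O)CC[C@H]2[C@]1(C)C[C@H](OC(C)=O)C[C@@](C)(C(=O)NI)[C@H]1[C@@H]3C(=O)OC | intermediate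
21 | 20-iodo amide (not isolated) | C14(OCCO4)C[C@]23C[C@@]1(OC(C)=O)CC[C@H]2[C@]1(CI)C[C@H](OC(C)=O)C[C@@](C)(C(N)=O)[C@H]1[C@@H]3C(=O)OC | intermediate
22 | cyclic imidate (19,20-iminolactone, ketal still in place; not isolated) | C14(OCCO4)C[C@]23C[C@@]1(OC(C)=O)CC[C@H]2[C@]12COC(=N)[C@](C)(C[C@@H](OC(C)=O)C1)[C@H]2[C@@H]3C(=O)OC | intermediate
23 | 16-oxo-17-nor-GA98 methyl ester 2,13-diacetate | O=C1C[C@]23C[C@@]1(OC(C)=O)CC[C@H]2[C@]12COC(=O)[C@](C)(C[C@@H](OC(C)=O)C1)[C@H]2[C@@H]3C(=O)OC | intermediate
24 | methyltriphenylphosphonium bromide | C[P+](c1ccccc1)(c1ccccc1)c1ccccc1.[Br-] | starting material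
25 | GA98 methyl ester 2,13-diacetate | C=C1C[C@]23C[C@@]1(OC(C)=O)CC[C@H]2[C@]12COC(=O)[C@](C)(C[C@@H](OC(C)=O)C1)[C@H]2[C@@H]3C(=O)OC | intermediate
26 | dipotassium 2β,13,20-trihydroxy-ent-gibberell-16-ene-7,19-dioate (ring-opened; not isolated) | C=C1C[C@]23C[C@@]1(O)CC[C@H]2[C@]1(CO)C[C@H](O)C[C@@](C)(C(=O)[O-])[C@H]1[C@@H]3C(=O)[O-].[K+].[K+] | intermediate
27 | GA98 (2β-hydroxy-GA44; 19,20-lactone of 2β,13,20-trihydroxy-ent-gibberell-16-ene-7,19-dioic acid, C7 acid free) | C=C1C[C@]23C[C@@]1(O)CC[C@H]2[C@]12COC(=O)[C@](C)(C[C@@H](O)C1)[C@H]2[C@@H]3C(=O)O | target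

**Step count and risks**

Total step count: 16. Longest linear sequence: 16 steps (from steviol 1).

Steps most likely to fail:

1. Step 14 (radical lactonisation). What may go wrong: the amidyl radical abstracts the axial hydrogen on C2 or C6 (both 1,5) instead of a C20 hydrogen, or the N-iodo amide undergoes ionic Hofmann rearrangement to the C4 isocyanate. Either would consume the C19 group without oxidising C20. Fallback: oxidise C20 biocatalytically at the end of the route, as the plant does. Setting out from 17, 1 M HCl in THF would free the ketone to give the 2β,13-diacetoxy-16-oxo acid F1. Methylenation with the ylide from 24 and KOtBu would give the 16-ene acid F2. KOH in aqueous methanol would give 2β-hydroxy-GA53 (GA97) F3. A recombinant gibberellin 20-oxidase (α-ketoglutaric acid, FeSO4, ascorbic acid, air, buffer pH 7) would hydroxylate the C20 methyl, the oxidation that converts GA53 into GA44, to give the ring-opened 20-hydroxy dicarboxylate (the dianion of 26). Acidification to pH 2.5 would close the lactone, and the fallback comes back to the route at 27.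

2. Step 9 (β,γ-dehydrogenation). What may go wrong: the carboxylate-bound palladium fails to metalate the hindered C3 methylene next to quaternary C4 (unproductive palladation of the C18 methyl, catalyst decay to palladium black), so that no alkene forms. Fallback: make the C2–O bond directly by carboxylate-directed C–H lactonisation and correct the configuration afterwards. From 12, [Fe(S,S-PDP)(MeCN)2](SbF6)2 with H2O2 in MeCN (no added carboxylic acid) would deliver oxygen to the axial γ-hydrogen on C2 and give the 19,2α-lactone F4. NH3 in methanol (sealed tube, 50 °C) would open the bridged lactone to the 2α-hydroxy 19-carboxamide F5. A Mitsunobu reaction with acetic acid (PPh3, diisopropyl azodicarboxylate, THF) would invert C2 and give the 2β-acetoxy amide F6, the 16-ketone counterpart of 19. F6 would be taken through the conditions of step 14 (no ketal to remove) and rejoins the route at 23.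

3. Step 11 (hydroboration). What may go wrong: slow addition of the bulky borane to the alkene flanked by quaternary C4, or loss of regiocontrol (boron on C3) if a smaller borane has to be used. Fallback: dihydroxylation followed by deoxygenation at C3. From 14, OsO4 (cat.) with N-methylmorpholine N-oxide in acetone/water would add from the β face to give the 2β,3β-diol F7. Ac2O in pyridine at 0 °C would acetylate only the equatorial 2β-hydroxyl to give the 2-monoacetate F8. PhOC(S)Cl with DMAP would convert the axial 3β-hydroxyl into the phenyl thionocarbonate F9. Bu3SnH with AIBN in toluene at 100 °C (Barton–McCombie deoxygenation) would remove the C3 oxygen and rejoin the route at 17.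

**Further compounds**

F1 | step 14 | 2β,13-diacetoxy-16-oxo-17-nor-ent-gibberellane-7,19-dioic acid 7-methyl ester | O=C1C[C@]23C[C@@]1(OC(C)=O)CC[C@H]2[C@]1(C)C[C@H](OC(C)=O)C[C@@](C)(C(=O)O)[C@H]1[C@@H]3C(=O)OC
F2 | step 14 | 2β,13-diacetoxy-ent-gibberell-16-ene-7,19-dioic acid 7-methyl ester | C=C1C[C@]23C[C@@]1(OC(C)=O)CC[C@H]2[C@]1(C)C[C@H](OC(C)=O)C[C@@](C)(C(=O)O)[C@H]1[C@@H]3C(=O)OC
F3 | step 14 | 2β-hydroxy-GA53 (GA97) | C=C1C[C@]23C[C@@]1(O)CC[C@H]2[C@]1(C)C[C@H](O)C[C@@](C)(C(=O)O)[C@H]1[C@@H]3C(=O)O
F4 | step 9 | 13-acetoxy-16-oxo-17-nor-ent-gibberellane-7,19-dioic acid 7-methyl ester 19,2α-lactone | O=C1C[C@]23C[C@@]1(OC(C)=O)CC[C@H]2[C@]1(C)C[C@@H]4C[C@@](C)(C(=O)O4)[C@H]1[C@@H]3C(=O)OC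
F5 | step 9 | 2α-hydroxy 19-carboxamide (13-acetoxy, 16-oxo, 17-nor, C7 methyl ester) | O=C1C[C@]23C[C@@]1(OC(C)=O)CC[C@H]2[C@]1(C)C[C@@H](O)C[C@@](C)(C(N)=O)[C@H]1[C@@H]3C(=O)OC
F6 | step 9 | 2β,13-diacetoxy 19-carboxamide with free 16-ketone (17-nor, C7 methyl ester) | O=C1C[C@]23C[C@@]1(OC(C)=O)CC[C@H]2[C@]1(C)C[C@H](OC(C)=O)C[C@@](C)(C(N)=O)[C@H]1[C@@H]3C(=O)OC
F7 | step 11 | 13-acetoxy-16,16-ethylenedioxy-2β,3β-dihydroxy-17-nor-ent-gibberellane-7,19-dioic acid 7-methyl ester | C14(OCCO4)C[C@]23C[C@@]1(OC(C)=O)CC[C@H]2[C@]1(C)C[C@H](O)[C@H](O)[C@@](C)(C(=O)O)[C@H]1[C@@H]3C(=O)OC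
F8 | step 11 | 2β,13-diacetoxy-16,16-ethylenedioxy-3β-hydroxy-17-nor-ent-gibberellane-7,19-dioic acid 7-methyl ester | C14(OCCO4)C[C@]23C[C@@]1(OC(C)=O)CC[C@H]2[C@]1(C)C[C@H](OC(C)=O)[C@H](O)[C@@](C)(C(=O)O)[C@H]1[C@@H]3C(=O)OC
F9 | step 11 | 3β-O-(phenoxythiocarbonyl) derivative of F8 | C14(OCCO4)C[C@]23C[C@@]1(OC(C)=O)CC[C@H]2[C@]1(C)C[C@H](OC(C)=O)[C@H](OC(=S)Oc5ccccc5)[C@@](C)(C(=O)O)[C@H]1[C@@H]3C(=O)OC
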